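Locants: C1 is the ring carbon bearing OH and C7H2OH, C2 bears the free OH, C3 and C6 bear the benzoates, and C4=C5 is the alkene. The cyclohexene ring is cut into two three-carbon pieces. C6, C1 and C2, each oxygenated, correspond to dihydroxyacetone, and because O2 and O6 lie on one ring face a single acetal can span them; C3, C4 and C5 correspond to acrolein. A proline-catalysed Michael–aldol annulation of 2,2-dimethyl-1,3-dioxan-5-one with 2-(phenylselanyl)propenal forms C5–C6 and C2–C3, closes the carbocycle as a 2,4-dioxabicyclo[3.3.1]nonan-9-one and sets C6, C2 and C3 at once. Selenium at C4 masks the C4=C5 alkene until the last step.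

Key step: step 2

Remark: β denotes the ring face that carries O2, O3 and O6, α the opposite face. The key-step product is drawn with selenium equatorial at C4 (the expected epimer); either C4 epimer would serve, because the last step removes this centre.

Step 1
Reactants: 1 acrolein + 2 benzeneselenenyl chloride
Product: 4 2-(phenylselanyl)prop-2-enal, via β-chloro aldehyde 3 (not isolated)
Conditions: CH2Cl2, −78 → 0 °C; then Et3N, 0 °C
Reagents that add atoms: none
Why: Electrophilic addition of the selenenyl chloride across the enal places selenium on the α-carbon and chloride on the β-carbon, and E1cB loss of HCl from this β-chloro aldehyde with Et3N gives the α-selanyl enal (addition–elimination α-selenenylation of an enal), which is used at once because it polymerises on standing.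

Step 2
Reactants: 5 2,2-dimethyl-1,3-dioxan-5-one + 4 2-(phenylselanyl)prop-2-enal
Product: 7 (1S,5R,6S,7S)-6-hydroxy-3,3-dimethyl-7-(phenylselanyl)-2,4-dioxabicyclo[3.3.1]nonan-9-one, via keto aldehyde 6 (not isolated)
Conditions: (S)-proline (30 mol %), DMF, 4 → 20 °C; 5 in excess, 4 added slowly
Reagents that add atoms: none
Why: Proposed new method: (S)-proline forms the enamine of 5, which adds through its α-carbon to the β-carbon of 4 (bond C5–C6); after protonation of the α-selanyl enol the catalyst-bound ketone re-forms an enamine toward the unsubstituted α-carbon, and this adds to the formyl group (bond C2–C3) before hydrolysis frees the catalyst. The closest known reaction types are the α,α′-annulation of preformed cyclic-ketone enamines with acrolein to bicyclo[3.3.1]nonan-9-ones and the proline-catalysed aldol and Michael additions of 5, so what is new is the catalytic, enantioselective merger on this ketone and this acceptor. The carbocycle closes by a 6-(enolendo)-exo-trig aldol addition, a favoured mode for enamines and enols. C6 is set by the catalyst, the acceptor being delivered by the carboxylic acid to the enamine face used in the known proline aldol reactions of 5, which corresponds to S; C2 follows from C6 because the acetal can bridge only cis oxygens; C3 should carry its hydroxyl equatorial on the chair carbocycle, cis to O2, by chair-like closure backed by retro-aldol equilibration; C4 is expected with selenium equatorial but is inconsequential, since step 8 erases it. The step needs conjugate addition to win over 1,2-addition and over a second alkylation, which the soft enamine, the α-selenium that shields the formyl carbon and stabilises the developing enol, the reversibility of the 1,2-adduct, an excess of 5 and slow addition of 4 are meant to secure.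

Step 3
Reactants: 7 bicyclic hydroxy ketone + 8 benzoyl chloride
Product: 9 (1S,5R,6S,7S)-3,3-dimethyl-9-oxo-7-(phenylselanyl)-2,4-dioxabicyclo[3.3.1]nonan-6-yl benzoate
Conditions: pyridine, DMAP (cat.), CH2Cl2, 0 → 20 °C
Reagents that add atoms: none
Why: Esterification of the equatorial secondary alcohol by DMAP-catalysed acylation with an acyl chloride locks the aldol against retro-aldol cleavage, and since both α-carbons of the ketone are bridgeheads and cannot enolise, neither β-elimination nor epimerisation can compete.

Step 4
Reactants: 9 keto benzoate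
Product: 10 (1S,5S,6S,7S)-3,3-dimethyl-9-methylidene-7-(phenylselanyl)-2,4-dioxabicyclo[3.3.1]nonan-6-yl benzoate
Conditions: Cp2TiMe2 (2 equiv), toluene/THF, 65 °C, dark
Reagents that add atoms: dimethyltitanocene Cp2TiMe2, [CH3-].[CH3-].c1cc[cH-]c1.c1cc[cH-]c1.[Ti+4]
Why: Petasis olefination, in which the titanium methylidene generated thermally from Cp2TiMe2 methylenates the strained, electron-poor bridging ketone ahead of the benzoate when the reagent is limited, is non-basic and leaves the selenide and the acetal untouched.

Step 5
Reactants: 10 methylidene acetal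
Product: 11 (1S,2S,4S,6S)-2,4-dihydroxy-3-methylidene-6-(phenylselanyl)cyclohexyl benzoate
Conditions: AcOH/H2O 4:1, 40 °C
Reagents that add atoms: none
Why: Acid-catalysed acetal hydrolysis, made easy by the strain of the bridging gem-dimethyl dioxane, frees O2 and O6 while the benzoate, the selenide and the two singly allylic carbinols are stable to aqueous acetic acid.

Step 6
Reactants: 11 diol + 8 benzoyl chloride
Product: 12 (1S,3S,4S,5S)-3-hydroxy-2-methylidene-5-(phenylselanyl)cyclohexane-1,4-diyl dibenzoate
Conditions: BzCl (1.1 equiv), pyridine, CH2Cl2, −30 → 0 °C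
Reagents that add atoms: none
Why: Regioselective esterification with a limited amount of acyl chloride at low temperature, in which O6–H sits between the sp2 carbon C1 and the methylene C5 whereas O2–H is flanked by C1 and the benzoate-bearing C3, so the less hindered O6 should be acylated first.

Step 7
Reactants: 12 dibenzoate
Product: 13 (1S,2S,3R,4S,5S)-2,3-dihydroxy-2-(hydroxymethyl)-5-(phenylselanyl)cyclohexane-1,4-diyl dibenzoate
Conditions: OsO4 (5 mol %), NMO (1.5 equiv), acetone/H2O 4:1, 0 → 20 °C
Reagents that add atoms: osmium tetroxide OsO4, O=[Os](=O)(=O)=O; N-methylmorpholine N-oxide, C[N+]1([O-])CCOCC1; water, O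
Why: Osmium-catalysed syn-dihydroxylation of the only alkene present, in which OsO4 should add to the α face, opposite to the three ring oxygens O2, O3 and O6 (osmylation anti to allylic oxygen, here reinforced by sterics), which places O1 trans and C7 cis to them and so sets C1, while the aryl alkyl selenide is expected to survive because selenoxides are themselves strong enough oxidants to reoxidise hexavalent osmium.

Step 8
Reactants: 13 triol selenide
Product: 15 (1R,4S,5S,6R)-5,6-dihydroxy-5-(hydroxymethyl)cyclohex-2-ene-1,4-diyl dibenzoate, via selenoxide 14 (not isolated)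
Conditions: 30% H2O2, pyridine, CH2Cl2, 0 → 20 °C
Reagents that add atoms: none
Why: Selenoxide elimination, in which H2O2 oxidises the selenide and the selenoxide undergoes syn-elimination at room temperature toward C5 and not toward the oxygen-bearing C3, as is general for β-acyloxy selenoxides, so the C4=C5 alkene is unveiled under nearly neutral conditions without touching a stereocentre or moving a benzoate.

Compound list
1 | acrolein (prop-2-enal) | C=CC=O | starting material
2 | benzeneselenenyl chloride | Cl[Se]c1ccccc1 | starting material
3 | 3-chloro-2-(phenylselanyl)propanal (racemic) | O=CC(CCl)[Se]c1ccccc1 | intermediate (not isolated)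
4 | 2-(phenylselanyl)prop-2-enal | C=C([Se]c1ccccc1)C=O | intermediate
5 | 2,2-dimethyl-1,3-dioxan-5-one | CC1(C)OCC(=O)CO1 | starting material
6 | 3-[(4S)-2,2-dimethyl-5-oxo-1,3-dioxan-4-yl]-2-(phenylselanyl)propanal (both epimers at the selenium-bearing carbon) | O=CC([Se]c1ccccc1)C[C@@H]1OC(C)(C)OCC1=O | intermediate (not isolated)
7 | (1S,5R,6S,7S)-6-hydroxy-3,3-dimethyl-7-(phenylselanyl)-2,4-dioxabicyclo[3.3.1]nonan-9-one | O=C1[C@@H]2C[C@H]([Se]c3ccccc3)[C@@H](O)[C@H]1OC(C)(C)O2 | intermediate
8 | benzoyl chloride | O=C(Cl)c1ccccc1 | starting material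
9 | (1S,5R,6S,7S)-3,3-dimethyl-9-oxo-7-(phenylselanyl)-2,4-dioxabicyclo[3.3.1]nonan-6-yl benzoate | O=C1[C@@H]2C[C@H]([Se]c3ccccc3)[C@@H](OC(=O)c3ccccc3)[C@H]1OC(C)(C)O2 | intermediate
10 | (1S,5S,6S,7S)-3,3-dimethyl-9-methylidene-7-(phenylselanyl)-2,4-dioxabicyclo[3.3.1]nonan-6-yl benzoate | C=C1[C@@H]2C[C@H]([Se]c3ccccc3)[C@@H](OC(=O)c3ccccc3)[C@H]1OC(C)(C)O2 | intermediate
11 | (1S,2S,4S,6S)-2,4-dihydroxy-3-methylidene-6-(phenylselanyl)cyclohexyl benzoate | C=C1[C@@H](O)C[C@H]([Se]c2ccccc2)[C@@H](OC(=O)c2ccccc2)[C@H]1O | intermediate
12 | (1S,3S,4S,5S)-3-hydroxy-2-methylidene-5-(phenylselanyl)cyclohexane-1,4-diyl dibenzoate | C=C1[C@@H](OC(=O)c2ccccc2)C[C@H]([Se]c2ccccc2)[C@@H](OC(=O)c2ccccc2)[C@H]1O | intermediate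
13 | (1S,2S,3R,4S,5S)-2,3-dihydroxy-2-(hydroxymethyl)-5-(phenylselanyl)cyclohexane-1,4-diyl dibenzoate | OC[C@@]1(O)[C@@H](OC(=O)c2ccccc2)C[C@H]([Se]c2ccccc2)[C@@H](OC(=O)c2ccccc2)[C@H]1O | intermediate
14 | selenoxide of 13, 5-(benzeneseleninyl)-2,3-dihydroxy-2-(hydroxymethyl)cyclohexane-1,4-diyl dibenzoate (ring configuration as in 13, both configurations at selenium) | OC[C@@]1(O)[C@@H](OC(=O)c2ccccc2)C[C@H]([Se](=O)c2ccccc2)[C@@H](OC(=O)c2ccccc2)[C@H]1O | intermediate (not isolated)
15 | (1R,4S,5S,6R)-5,6-dihydroxy-5-(hydroxymethyl)cyclohex-2-ene-1,4-diyl dibenzoate (CNP0212417.6) | O=C(O[C@H]1C=C[C@@H](OC(=O)c2ccccc2)[C@@H](O)[C@@]1(O)CO)c1ccccc1 | target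

Total step count: 8. Longest linear sequence: 8 steps (1 to 15).

Steps most likely to fail

Step 2 (Proposed new method). What may go wrong: 1,2-addition of the enamine to the formyl group or oligomerisation of 4 in place of conjugate addition; weak enantiofacial control in the conjugate addition; and reversal of the aldol ring closure, which is strained because the gem-dimethyl acetal cannot sit in a chair dioxane within the bicycle. The fallback uses known chemistry, sets out from 5 and comes back at 6 and then 7. Compound 5 is condensed with (S)-1-amino-2-(methoxymethyl)pyrrolidine (SAMP) to the hydrazone F1. Deprotonation with tBuLi (THF, −78 °C) and alkylation of the azaenolate with 3-bromo-1,1-dimethoxypropane at −100 → −78 °C gives the alkylated hydrazone F2, SAMP being the auxiliary enantiomer that delivers the (S)-configured ring carbon by the established sense of such azaenolate alkylations. Two-phase aqueous oxalic acid/Et2O removes the auxiliary and the dimethyl acetal to give the keto aldehyde F3. Amine-catalysed α-selenenylation of the aldehyde (N-(phenylselanyl)phthalimide, L-prolinamide cat., CH2Cl2) gives 6, isolated this time, and an amine-catalysed intramolecular aldol addition (pyrrolidinium acetate) closes it to 7.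

Step 7. What may go wrong: oxidation at selenium by the osmium/N-oxide system, which would trigger early syn-elimination and expose the new ring alkene to a second dihydroxylation. The fallback sets out from 12, comes back at 15 and exchanges the order of the last two operations. Compound 12 is oxidised at selenium (mCPBA, CH2Cl2, −78 °C) to the selenoxide F4 (not isolated), which eliminates on warming with iPr2NH to the diene F5. F5 is then dihydroxylated with catalytic OsO4 and a single equivalent of NMO at 0 °C, where the 1,1-disubstituted alkene next to the free allylic hydroxyl should react ahead of the ring alkene flanked by two benzoates, again from the α face, to give 15.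

Step 6. What may go wrong: acylation at O2 or at both hydroxyls, or migration of the O3 benzoyl group to O2 under the basic conditions. The fallback sets out from 11, comes back at 13 and postpones the acylation until C1 is quaternary. Compound 11 is dihydroxylated as in step 7 to the tetraol F6. 2,2-Dimethoxypropane with PPTS in acetone ties the terminal 1,2-diol O1/O7 into the spiro acetonide F7. In F7, O2–H is wedged between the quaternary C1 and the benzoate-bearing C3, whereas O6–H has the methylene C5 on one side, so benzoylation (BzCl, pyridine, 0 °C) should single out O6 and give the dibenzoate F8. Aqueous 80% AcOH then removes the acetonide to give 13.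

Further compounds
F1 | step 2 | (S)-N-(2,2-dimethyl-1,3-dioxan-5-ylidene)-2-(methoxymethyl)pyrrolidin-1-amine (SAMP hydrazone of 5) | COC[C@@H]1CCCN1N=C1COC(C)(C)OC1
F2 | step 2 | (S)-N-[(4S)-4-(3,3-dimethoxypropyl)-2,2-dimethyl-1,3-dioxan-5-ylidene]-2-(methoxymethyl)pyrrolidin-1-amine | COC[C@@H]1CCCN1N=C1COC(C)(C)O[C@H]1CCC(OC)OC
F3 | step 2 | 3-[(4S)-2,2-dimethyl-5-oxo-1,3-dioxan-4-yl]propanal | O=CCC[C@@H]1OC(C)(C)OCC1=O
F4 | step 7 | selenoxide of 12, 5-(benzeneseleninyl)-3-hydroxy-2-methylidenecyclohexane-1,4-diyl dibenzoate (ring configuration as in 12, both configurations at selenium) | C=C1[C@@H](OC(=O)c2ccccc2)C[C@H]([Se](=O)c2ccccc2)[C@@H](OC(=O)c2ccccc2)[C@H]1O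
F5 | step 7 | (1S,4R,5S)-5-hydroxy-6-methylidenecyclohex-2-ene-1,4-diyl dibenzoate | C=C1[C@@H](OC(=O)c2ccccc2)C=C[C@@H](OC(=O)c2ccccc2)[C@H]1O
F6 | step 6 | 2,3,4-trihydroxy-3-(hydroxymethyl)-6-(phenylselanyl)cyclohexyl benzoate, the O6-debenzoyl analogue of 13 with the same configuration | OC[C@@]1(O)[C@@H](O)C[C@H]([Se]c2ccccc2)[C@@H](OC(=O)c2ccccc2)[C@H]1O
F7 | step 6 | 1,7-O-isopropylidene derivative of F6 (spiro 2,2-dimethyl-1,3-dioxolane on C1 and C7, O2–H and O6–H free) | CC1(C)OC[C@@]2(O1)[C@@H](O)C[C@H]([Se]c3ccccc3)[C@@H](OC(=O)c3ccccc3)[C@H]2O
F8 | step 6 | O6-benzoate of F7, the 1,7-O-isopropylidene derivative of 13 | CC1(C)OC[C@@]2(O1)[C@@H](OC(=O)c3ccccc3)C[C@H]([Se]c3ccccc3)[C@@H](OC(=O)c3ccccc3)[C@H]2O
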